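The isomer of the product stops rising.

| flask | substrate | partner | catalyst | remark | time |
|---|---|---|---|---|---|
| midnight | 0.40 M | 0.30 M | 60 mM | run made earlier |  |
| autumn | 0.40 M | 1.2 M | 60 mM | run made earlier |  |
| summer | 0.40 M | 0.60 M | 30 mM | run made earlier |  |
| flask | 0.40 M | 0.600 M | 60 mM |  | 8.0 min |

- midnight (time / min: isomer of the product / %, target / %): 0.500: 6.4, 9.0; 1.33: 11.3, 3.2; 3.00: 14.0, 0.3; 6.00: 13.7, 0.3
- autumn (time / min: isomer of the product / %, target / %): 1.50: 35.3, 8.4; 3.00: 39.7, 1.4; 5.00: 39.3, 0; 6.00: 39.2, 0
- summer (time / min: isomer of the product / %, target / %): 0.833: 14.2, 11.8; 2.50: 20.8, 1.7; 4.00: 21.9, 0.5; 6.00: 21.2, 0.3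

(readings scatter by 0.3 percentage points)

- ratio of isomer of the product to target at 0.12 s
- ratio of isomer of the product to target at 8.0 s
- ratio of isomer of the product to target at 8.0 min
- which of isomer of the product and target there is more of at 8.0 min



The midnight run reads 14.0% of isomer at 3.00 min and 13.7% at 6.00 min. Taken one to one, that isomer holds 0.0548 M of partner, less than the 0.30 M charged, so the stop is not explained by the charge being used up in isomer. The target gives a clue. Its fall between the first two readings is 1.25 min⁻¹ in the midnight run and 1.16 min⁻¹ in the summer run, which has half the catalyst and twice the partner. The half-time read from the summer fall is about 0.598 min, far shorter than the 8.0 min of the flask.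

My own reckoning takes this as partner being lost first-order on that clock, whatever its charge. Substrate then feels a pseudo-first-order pull proportional to c(partner), and the time integral of c(partner) is proportional to the charge. The logarithm of the inverse of the share of substrate not turned into isomer, divided by the partner charged, should therefore hold roughly steady. This is the capture number. It reads 0.491 M⁻¹ in the midnight run and 0.415 M⁻¹ in the autumn run, both at the catalyst of the flask. The partner charge of the flask is their geometric mean, so the mean of the two is taken as its capture number 0.453 M⁻¹. The flask should then end near 23.8% of isomer. Late target reads 0.3% in the midnight run, with a scatter of 0.3 percentage points, so that reading gives no late ratio for the flask, but it stands below the isomer reckoned, and the reckoning puts isomer ahead at 8.0 min.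

The forecast gave ratios of 0.07, 0.2 and 1000 at 0.12 s, 8.0 s and 8.0 min, with isomer of the product ahead at the last time, calling the last ratio “very large and poorly defined”.

The flask gives ratios of 0.0203, 0.157 and 278 at those times, with isomer of the product ahead at 8.0 min: 23.6% against 0.0850% of target.

    substrate + partner ⇌ target (K = 0.810 M⁻¹, k = 0.490 M⁻¹ s⁻¹)
    substrate + partner ⇌ isomer of the product (K = 45.0 M⁻¹, k = 0.00940 M⁻¹ s⁻¹)
    target + catalyst ⇌ isomer of the product + catalyst, rate k3*[catalyst]*[target] forward; the back reaction follows from the equilibrium constant (k = 0.110 M⁻¹ s⁻¹)
    partner → decomposed reagent (k = 0.0200 s⁻¹)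

The isomer of the flask corresponds to a capture number of 0.449 M⁻¹, against the 0.453 M⁻¹ reckoned, and its partner, with a half-life of 0.58 min by the step to decomposed reagent alone, stands at 0.22% of its charge at 8.0 min. The neighbouring flask, the same recipe with 0.15 M of partner, lies below the midnight charge, so the reckoning gives it the midnight number 0.491 M⁻¹, and that gives 7.10% of isomer. That neighbour holds 7.12% of isomer at 8.0 min.

The runs come from a simulation from invented constants, noise included.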